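The earlier runs and the new flask were generated by integration for an exercise; noise was put on by code.

No constant is given, so read one from Friday's run and carry it to the flask.

common to all: free catalyst 0.1 mol%; added ligand 2.6 mM

|  | left-handed substrate | right-handed substrate | partner | remark | time |
|---|---|---|---|---|---|
| Friday's | 0.50 M | 0.50 M | 2 equiv | run made earlier |  |
| flask | 1.0 M | 1.0 M | 2.00 equiv |  | 8.0 min |

Friday's run (percent of the left-handed substrate and right-handed substrate together charged)

| time / min | left-handed substrate / % | right-handed substrate / % |
|---|---|---|
| 0.833 | 44.4 | 49.0 |
| 1.50 | 41.9 | 49.6 |
| 2.50 | 38.0 | 49.6 |
| 3.00 | 36.8 | 49.3 |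
| 4.00 | 33.7 | 48.9 |
| 5.00 | 31.9 | 49.3 |

(each reading ± 0.5 percentage points)

- free catalyst is single-handed; left-handed substrate and right-handed substrate are mirror images of each other, charged as a racemate, each of them at the stated concentration
- an excess is the difference of the two amounts in percent of their sum
- an excess is below zero if the other one leads
- no earlier run changes the charge of free catalyst; that part of a forecast is a guess

- part of the left-handed substrate and right-handed substrate charged together that has reacted at 8.0 min
- excess of left-handed product over right-handed product in the product at 8.0 min
- excess of right-handed substrate over left-handed substrate among what is left of the two at 8.0 min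

Work with fractions left, not fractions made. Friday's last reading gives 31.9 for the selectivity factor s, the logarithm of the fraction of left-handed substrate left over the logarithm of the fraction of right-handed substrate left. The reading before it gives 17.7, so take these as the two ends: the right-handed loss in them is 0.7 percentage points and 1.1 points, against a scatter of 0.5 points.

Next bracket L, the logarithm of one over the fraction of left-handed substrate left. Friday's pseudo-first-order constant, taken up to its last reading, reads 0.0899 min⁻¹. For the slow end, guess first order in catalyst, whose concentration rises by a factor 2.00, and let partner count for nothing: L = 1.44. For the fast end, count partner too, at its mean over each run, with the flask's ending near 0.5 of its charge: L = 2.38.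

The right-handed fraction left is exp(−L/s). The product excess is the difference of the two fractions left over what has reacted of both. Slow with high s gives an estimated ceiling of 89.1%. Fast with low s gives an estimated floor of 75.7%. Commit to the middle, 82.4%.

The forecast gives 46% reacted, product excess 89% and substrate excess 76%, holding that “selectivity afterwards is high (s of 30 or more)”. Its product excess stands at the ceiling.

The flask gives 47.8%, 80.7% and 73.8%. Its product excess lies below the ceiling and above the floor.

    2 free catalyst ⇌ resting dimer, settled at all times (K = 550 M⁻¹)
    partner + catalyst intermediate B → free catalyst + right-handed product (k = 2.30 M⁻¹ s⁻¹)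
    free catalyst + right-handed substrate ⇌ catalyst intermediate B (K = 0.260 M⁻¹, k = 320 M⁻¹ s⁻¹)
    partner + catalyst intermediate A → free catalyst + left-handed product (k = 4.80 M⁻¹ s⁻¹)
    free catalyst + left-handed substrate ⇌ catalyst intermediate A (K = 2.60 M⁻¹, k = 1100 M⁻¹ s⁻¹)
    free catalyst + added ligand ⇌ idle complex (K = 1100 M⁻¹, k = 4.70 M⁻¹ s⁻¹)

The flask's fractions left give s = 20.6. Carry it to the neighbour with 0.4 mol% of free catalyst: that flask keeps 0.22% of its left-handed substrate, so s predicts a product excess of 59.0%, and it gives 59.0%. The return of catalyst intermediate B to free catalyst and right-handed substrate holds the excess up: the asked flask without that return gives −48.8% instead of 80.7%.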